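Numbering (chamigrane): ring B is C1–C6 with C2–Br and C3(CH3)–Cl, C6 is the spiro carbon, ring A is C6–C11 with C7=CH2, C8–OH, C9=C10–Br and C11(CH3)2.
Cuts, late to early: C7=CH2 (back to a C7 ketone), C8–O and C10–Br (back to the ring-A enone through its silyl dienol ethers), C2–Br and C3–Cl (back to a C2=C3 alkene).
Enabling feature: the vicinal C2–Br/C3(CH3)–Cl pair of ring B is the BrCl adduct of a trisubstituted C2=C3 alkene lying opposite the spiro carbon C6, so C2=C3 is cut by ring-closing metathesis to an allyl arm and a 3-methylbut-3-enyl arm on C6; C6–C1 and C6–C5 are then cut to 5,5-dimethylcyclohex-2-en-1-one.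
Forward: ring A is bought, the two arms are put on C6 (enolate alkylation, then decarboxylative allylation), ring B is closed by metathesis and halogenated, and ring A is functionalised last.
Stereochemistry: C6 from the chiral palladium phosphinooxazoline catalyst, C2 and C3 from anti addition of BrCl to the alkene face away from the axial C7, C8 from the chiral ketone catalyst of a Shi epoxidation.

Key step: step 5

Remark: atoms are addressed by the chamigrane numbers above, while compound names use spiro[5.5]undecane numbering. Ring B is assumed to hold C11 equatorial and C7 axial, because an axial C11 would turn one of its methyl groups into ring B.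

Step 1
Reactants: 1 3-methylbut-3-en-1-ol
Product: 2 4-iodo-2-methylbut-1-ene
Conditions: I2, PPh3, imidazole, CH2Cl2, 0 °C → rt
Reagents that add atoms: iodine [I][I]
Why: Appel-type iodination of a primary alcohol runs by SN2 displacement of the alkoxyphosphonium ion by iodide and leaves the 1,1-disubstituted alkene alone, giving the iodide that the hindered alkylation of step 2 needs.

Step 2
Reactants: 3 5,5-dimethylcyclohex-2-en-1-one; 2 4-iodo-2-methylbut-1-ene
Product: 5 rac-5,5-dimethyl-6-(3-methylbut-3-en-1-yl)cyclohex-2-en-1-one, via lithium dienolate 4 (not isolated)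
Conditions: LiN(i-Pr)2, THF, −78 °C; then 2, DMPU, −78 → 0 °C
Reagents that add atoms: none
Why: Kinetic α′-deprotonation of the enone gives the cross-conjugated lithium dienolate, which is alkylated at C6 by the primary iodide (SN2 enolate alkylation); the stereocentre formed is racemic and is erased in step 3.

Step 3
Reactants: 5 rac-5,5-dimethyl-6-(3-methylbut-3-en-1-yl)cyclohex-2-en-1-one; 6 allyl chloroformate
Product: 8 allyl 3,3-dimethyl-2-(3-methylbut-3-en-1-yl)cyclohexa-1,5-dien-1-yl carbonate, via lithium dienolate 7 (not isolated)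
Conditions: LiN(i-Pr)2, TMEDA, THF, −78 °C; then 6, −78 °C → rt
Reagents that add atoms: none
Why: The remaining α′-proton is removed to give the tetrasubstituted lithium dienolate, and the hard chloroformate in the presence of TMEDA reacts at oxygen (enolate O-acylation), which fixes the enolate regiochemistry for step 4 and flattens C6.

Step 4
Reactants: 8 allyl 3,3-dimethyl-2-(3-methylbut-3-en-1-yl)cyclohexa-1,5-dien-1-yl carbonate
Product: 9 (R)-6-allyl-5,5-dimethyl-6-(3-methylbut-3-en-1-yl)cyclohex-2-en-1-one
Conditions: Pd2(dba)3 (2.5 mol %), (S)-4-tert-butyl-2-{2-[bis(4-trifluoromethylphenyl)phosphanyl]-5-(trifluoromethyl)phenyl}-4,5-dihydrooxazole (6 mol %), toluene, 30 °C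
Reagents that add atoms: none
Why: Decarboxylative asymmetric allylic alkylation (Tsuji type): zerovalent palladium ionises the allyl carbonate, CO2 is lost and the allyl group is transferred to C6 of the palladium enolate inside the chiral phosphinooxazoline pocket, so the catalyst alone sets the quaternary stereocentre, and the (S)-ligand, which leads to (S)-2-allyl-2-methylcyclohexanone in the parent case, is expected to give the (R)-ketone here because the same enolate face is attacked while the gem-dimethyl ring carbon outranks allyl.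

Step 5
Reactants: 9 (R)-6-allyl-5,5-dimethyl-6-(3-methylbut-3-en-1-yl)cyclohex-2-en-1-one
Product: 10 (R)-5,5,9-trimethylspiro[5.5]undeca-2,8-dien-1-one
Conditions: second-generation Grubbs catalyst (H2IMes)(PCy3)Cl2Ru=CHPh (5 mol %), CH2Cl2 (0.01 M), 40 °C
Reagents that add atoms: none
Why: Ring-closing olefin metathesis: the ruthenium benzylidene exchanges onto the monosubstituted allyl alkene, the new alkylidene adds in a [2+2] sense to the 1,1-disubstituted alkene of the other arm, and cycloreversion of the ruthenacyclobutane releases the ring and, after turnover, ethylene. The closest known reaction type is the metathesis closure of 1,6-dienes to trisubstituted spirocyclohexenes next to a quaternary carbon. Ring B (C1–C6) is closed as a six-membered carbocycle by forming the C2=C3 bond, the two arms being held together on the quaternary C6 (Thorpe–Ingold effect). No stereocentre is formed and C6 is not touched. The step needs ring closure to win over cross-metathesis and over engagement of the ring-A alkene; high dilution, the slow intermolecular reaction of the 1,1-disubstituted alkene and the electron-poor, hindered enone alkene secure this. Loss of ethylene drives the closure.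

Step 6
Reactants: 10 (R)-5,5,9-trimethylspiro[5.5]undeca-2,8-dien-1-one
Product: 11 (6R,8S,9S)-8-bromo-9-chloro-5,5,9-trimethylspiro[5.5]undec-2-en-1-one
Conditions: NBS, HCl (2 M in Et2O), CH2Cl2, −78 → −40 °C
Reagents that add atoms: N-bromosuccinimide O=C1CCC(=O)N1Br; hydrogen chloride Cl
Why: Electrophilic anti bromochlorination with BrCl made in the flask: with C11 equatorial and the carbonyl carbon C7 axial on ring B, the bromonium ion that can be opened is the one on the alkene face away from C7, and chloride enters at the tertiary carbon C3 (Markovnikov) from the opposite face, far from C7, so that C2–Br (cis to C11) and C3–Cl (cis to C7) are set together as the trans-diequatorial pair while the electron-poor enone alkene does not react.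

Step 7
Reactants: 11 (6R,8S,9S)-8-bromo-9-chloro-5,5,9-trimethylspiro[5.5]undec-2-en-1-one
Product: 13 (6R,8S,9S)-4,8-dibromo-9-chloro-5,5,9-trimethylspiro[5.5]undec-2-en-1-one (both C4 epimers), via trimethylsilyl dienol ether 12 (not isolated)
Conditions: TMSOTf, Et3N, CH2Cl2, 0 °C; evaporate, pentane, filter; NBS, THF, −78 °C
Reagents that add atoms: N-bromosuccinimide O=C1CCC(=O)N1Br
Why: Soft enolisation can only remove a γ-proton because C6 is quaternary, and the resulting silyl dienol ether is brominated by NBS at its γ-terminus C10, as in the 6-bromination of steroidal 3,5-dienol ethers, to return the conjugated enone; the C10 configuration does not matter because C10 becomes sp2 in step 8.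

Step 8
Reactants: 13 (6R,8S,9S)-4,8-dibromo-9-chloro-5,5,9-trimethylspiro[5.5]undec-2-en-1-one (both C4 epimers)
Product: 14 tert-butyl{[(6R,8S,9S)-4,8-dibromo-9-chloro-5,5,9-trimethylspiro[5.5]undeca-1,3-dien-1-yl]oxy}dimethylsilane
Conditions: TBSOTf, Et3N, CH2Cl2, 0 °C → rt
Reagents that add atoms: tert-butyldimethylsilyl triflate CC(C)(C)[Si](C)(C)OS(=O)(=O)C(F)(F)F
Why: Soft enolisation again removes the only enolisable proton, the C10–H now acidified by bromine, and O-silylation gives the silyl dienol ether in which the C9=C10–Br vinyl bromide is in place.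

Step 9
Reactants: 14 tert-butyl{[(6R,8S,9S)-4,8-dibromo-9-chloro-5,5,9-trimethylspiro[5.5]undeca-1,3-dien-1-yl]oxy}dimethylsilane
Product: 16 (2R,6R,8S,9S)-4,8-dibromo-9-chloro-2-hydroxy-5,5,9-trimethylspiro[5.5]undec-3-en-1-one, via silyloxy epoxide 15 (not isolated)
Conditions: D-fructose-derived Shi ketone (1,2:4,5-di-O-isopropylidene-β-D-erythro-hexo-2,3-diulopyranose, 30 mol %), KHSO5, K2CO3, Bu4NHSO4, MeCN/CH2(OMe)2/aq. Na2B4O7, 0 °C
Reagents that add atoms: potassium peroxymonosulfate [K+].[O-]S(=O)(=O)OO
Why: Rubottom-type oxidation in its asymmetric Shi form: the chiral dioxirane epoxidises the electron-rich C7=C8 enol ether and not the bromine-deactivated C9=C10 bond, the silyloxy epoxide collapses to the α-hydroxy ketone, and the C8 configuration is set by the catalyst (spiro transition state, the D-fructose-derived ketone being expected to attack the face that gives 8R by analogy with 1-arylcyclohexenes and cyclic silyl enol ethers) because ring B hardly differentiates the two faces of ring A.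

Step 10
Reactants: 16 (2R,6R,8S,9S)-4,8-dibromo-9-chloro-2-hydroxy-5,5,9-trimethylspiro[5.5]undec-3-en-1-one
Product: 17 (2R,6R,8S,9S)-4,8-dibromo-9-chloro-5,5,9-trimethyl-2-[(triethylsilyl)oxy]spiro[5.5]undec-3-en-1-one
Conditions: TESOTf, 2,6-lutidine, CH2Cl2, −78 °C
Reagents that add atoms: triethylsilyl triflate CC[Si](CC)(CC)OS(=O)(=O)C(F)(F)F
Why: O-silylation of the secondary alcohol with a silyl triflate and a hindered pyridine base at low temperature is faster than enolisation, so the doubly activated C8–H is kept and the hydroxyl is masked for the titanium reagent.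

Step 11
Reactants: 17 (2R,6R,8S,9S)-4,8-dibromo-9-chloro-5,5,9-trimethyl-2-[(triethylsilyl)oxy]spiro[5.5]undec-3-en-1-one
Product: 18 triethyl{[(2R,6S,8S,9S)-4,8-dibromo-9-chloro-5,5,9-trimethyl-1-methylidenespiro[5.5]undec-3-en-2-yl]oxy}silane
Conditions: Cp2TiMe2, toluene/THF, 70 °C, dark
Reagents that add atoms: dimethyltitanocene C[Ti](C)(C1C=CC=C1)C1C=CC=C1
Why: Petasis methylenation: on heating the reagent loses methane to give Cp2Ti=CH2, which adds to the hindered ketone in a [2+2] sense and cycloreverts to the alkene and titanocene oxide, and being non-basic it should leave the enolisable C8–H and the alkyl halides alone where a phosphorus ylide would not.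

Step 12
Reactants: 18 triethyl{[(2R,6S,8S,9S)-4,8-dibromo-9-chloro-5,5,9-trimethyl-1-methylidenespiro[5.5]undec-3-en-2-yl]oxy}silane
Product: 19 (2R,6S,8S,9S)-4,8-dibromo-9-chloro-5,5,9-trimethyl-1-methylidenespiro[5.5]undec-3-en-2-ol
Conditions: HF·pyridine, pyridine, THF, 0 °C
Reagents that add atoms: none
Why: Fluoride-driven cleavage of the Si–O bond, buffered with pyridine so that the doubly allylic alcohol does not ionise, frees the C8 hydroxyl without touching the vinyl bromide, the secondary bromide or the tertiary chloride.

Compound list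
1 | 3-methylbut-3-en-1-ol | C=C(C)CCO | starting material
2 | 4-iodo-2-methylbut-1-ene | C=C(C)CCI | intermediate
3 | 5,5-dimethylcyclohex-2-en-1-one | O=C1C=CCC(C)(C)C1 | starting material
4 | lithium 3,3-dimethylcyclohexa-1,5-dien-1-olate (α′-dienolate of 3) | [Li]OC1=CC(C)(C)CC=C1 | intermediate
5 | rac-5,5-dimethyl-6-(3-methylbut-3-en-1-yl)cyclohex-2-en-1-one | O=C1C=CCC(C)(C)C1CCC(C)=C | intermediate
6 | allyl chloroformate | C=CCOC(=O)Cl | starting material
7 | lithium 3,3-dimethyl-2-(3-methylbut-3-en-1-yl)cyclohexa-1,5-dien-1-olate (α′-dienolate of 5) | [Li]OC1=C(CCC(C)=C)C(C)(C)CC=C1 | intermediate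
8 | allyl 3,3-dimethyl-2-(3-methylbut-3-en-1-yl)cyclohexa-1,5-dien-1-yl carbonate | C=CCOC(=O)OC1=C(CCC(C)=C)C(C)(C)CC=C1 | intermediate
9 | (R)-6-allyl-5,5-dimethyl-6-(3-methylbut-3-en-1-yl)cyclohex-2-en-1-one | O=C1C=CCC(C)(C)[C@]1(CC=C)CCC(C)=C | intermediate
10 | (R)-5,5,9-trimethylspiro[5.5]undeca-2,8-dien-1-one | O=C1C=CCC(C)(C)[C@]12CCC(C)=CC2 | intermediate
11 | (6R,8S,9S)-8-bromo-9-chloro-5,5,9-trimethylspiro[5.5]undec-2-en-1-one | O=C1C=CCC(C)(C)[C@]12CC[C@](C)(Cl)[C@@H](Br)C2 | intermediate
12 | trimethyl{[(6R,8S,9S)-8-bromo-9-chloro-5,5,9-trimethylspiro[5.5]undeca-1,3-dien-1-yl]oxy}silane | C[Si](C)(C)OC1=CC=CC(C)(C)[C@]12CC[C@](C)(Cl)[C@@H](Br)C2 | intermediate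
13 | (6R,8S,9S)-4,8-dibromo-9-chloro-5,5,9-trimethylspiro[5.5]undec-2-en-1-one, both C4 epimers | O=C1C=CC(Br)C(C)(C)[C@]12CC[C@](C)(Cl)[C@@H](Br)C2 | intermediate
14 | tert-butyl{[(6R,8S,9S)-4,8-dibromo-9-chloro-5,5,9-trimethylspiro[5.5]undeca-1,3-dien-1-yl]oxy}dimethylsilane | CC(C)(C)[Si](C)(C)OC1=CC=C(Br)C(C)(C)[C@]12CC[C@](C)(Cl)[C@@H](Br)C2 | intermediate
15 | 1,2-epoxide of 14 (1-tert-butyldimethylsilyloxy-1,2-epoxy-4,8-dibromo-9-chloro-5,5,9-trimethylspiro[5.5]undec-3-ene, epoxide oxygen on the C2 face that becomes the 2R hydroxyl) | CC(C)(C)[Si](C)(C)O[C@@]12O[C@@H]1C=C(Br)C(C)(C)[C@]23CC[C@](C)(Cl)[C@@H](Br)C3 | intermediate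
16 | (2R,6R,8S,9S)-4,8-dibromo-9-chloro-2-hydroxy-5,5,9-trimethylspiro[5.5]undec-3-en-1-one | O=C1[C@H](O)C=C(Br)C(C)(C)[C@]12CC[C@](C)(Cl)[C@@H](Br)C2 | intermediate
17 | (2R,6R,8S,9S)-4,8-dibromo-9-chloro-5,5,9-trimethyl-2-[(triethylsilyl)oxy]spiro[5.5]undec-3-en-1-one | O=C1[C@H](O[Si](CC)(CC)CC)C=C(Br)C(C)(C)[C@]12CC[C@](C)(Cl)[C@@H](Br)C2 | intermediate
18 | triethyl{[(2R,6S,8S,9S)-4,8-dibromo-9-chloro-5,5,9-trimethyl-1-methylidenespiro[5.5]undec-3-en-2-yl]oxy}silane | C=C1[C@H](O[Si](CC)(CC)CC)C=C(Br)C(C)(C)[C@]12CC[C@](C)(Cl)[C@@H](Br)C2 | intermediate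
19 | (2R,6S,8S,9S)-4,8-dibromo-9-chloro-5,5,9-trimethyl-1-methylidenespiro[5.5]undec-3-en-2-ol, by chamigrane numbering (2S,3S,6S,8R)-2,10-dibromo-3-chlorochamigra-7(14),9-dien-8-ol | C=C1[C@H](O)C=C(Br)C(C)(C)[C@]12CC[C@](C)(Cl)[C@@H](Br)C2 | target

Total step count: 12.
Longest linear sequence: 12 steps (1 → 2 → 5 → … → 19); counted from enone 3 it is 11.

Steps most likely to fail

Step 6. Chloride may open the bromonium ion in the usual diaxial sense at the secondary carbon C2 instead of at the tertiary C3, because attack at C3 has to pass through a twist-boat; this would erode the regiochemistry of the addition. The fallback sets out from 10 and accepts that opening. BrCl is added from Bu4N[BrCl2] in CH2Cl2, where halide-assisted diaxial opening should dominate, to give (6R,8R,9R)-9-bromo-8-chloro-5,5,9-trimethylspiro[5.5]undec-2-en-1-one F1 (bromine axial on C3 on the C11 face, chlorine axial on C2 on the C7 face). Warming F1 in MeCN at 60–80 °C should then bring about the known diaxial-to-diequatorial 1,2-interchange of trans-vicinal dihalides, in which each halogen moves to the neighbouring carbon on its own face. The driving forces would be relief of the syn-axial chlorine/C7 contact and the stronger tertiary C–Cl bond; the product is 11, where the route is rejoined. A mixture of 11 and F1 from step 6 can be converged in the same way.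

Step 9. Oxygen transfer to the enol ether beside the spiro carbon may be slow or poorly face-selective, and the carbonate buffer may enolise the doubly activated C8–H of the product, scrambling C8 or moving the alkene into conjugation. The fallback sets the stereocentre by carbonyl reduction instead of alkene oxidation and sets out from 14. A plain Rubottom oxidation (mCPBA, NaHCO3, CH2Cl2, −20 °C) should give 16 together with its epimer (2S,6R,8S,9S)-4,8-dibromo-9-chloro-2-hydroxy-5,5,9-trimethylspiro[5.5]undec-3-en-1-one F2. The mixture is oxidised with Dess–Martin periodinane to the non-enolisable (6R,8S,9S)-4,8-dibromo-9-chloro-5,5,9-trimethylspiro[5.5]undec-3-ene-1,2-dione F3. A Corey–Bakshi–Shibata reduction then reduces the unhindered C2 carbonyl (C8 by chamigrane numbering) under catalyst control and returns 16. The conditions are (S)-1-methyl-3,3-diphenyltetrahydro-1H,3H-pyrrolo[1,2-c][1,3,2]oxazaborole with catecholborane in toluene at −78 °C. The (S)-catalyst is expected to give the 2R alcohol if the acyl carbon C1 acts as the large group; otherwise the antipodal catalyst is used.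

Step 11. Methylidene transfer to a ketone flanked by the spiro carbon and the silyloxy carbon may be too slow at 70 °C, so that thermal enolisation at C8 or decomposition of the titanium reagent wins. The fallback is a Peterson olefination and sets out from 17. Me3SiCH2Li with CeCl3 in THF at −78 °C, a weakly basic nucleophile that adds to hindered enolisable ketones, should give (2R,6R,8S,9S)-4,8-dibromo-9-chloro-5,5,9-trimethyl-2-[(triethylsilyl)oxy]-1-[(trimethylsilyl)methyl]spiro[5.5]undec-3-en-1-ol F4 (C1 configuration irrelevant). HF·pyridine in THF (0 °C → rt) should then effect the acid-induced elimination of the β-hydroxysilane and cleave the triethylsilyl ether in the same flask, so this fallback rejoins the route at the target 19.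

Further compounds
F1 | step 6 | (6R,8R,9R)-9-bromo-8-chloro-5,5,9-trimethylspiro[5.5]undec-2-en-1-one | O=C1C=CCC(C)(C)[C@]12CC[C@@](C)(Br)[C@H](Cl)C2
F2 | step 9 | (2S,6R,8S,9S)-4,8-dibromo-9-chloro-2-hydroxy-5,5,9-trimethylspiro[5.5]undec-3-en-1-one | O=C1[C@@H](O)C=C(Br)C(C)(C)[C@]12CC[C@](C)(Cl)[C@@H](Br)C2
F3 | step 9 | (6R,8S,9S)-4,8-dibromo-9-chloro-5,5,9-trimethylspiro[5.5]undec-3-ene-1,2-dione | O=C1C(=O)C=C(Br)C(C)(C)[C@]12CC[C@](C)(Cl)[C@@H](Br)C2
F4 | step 11 | (2R,6R,8S,9S)-4,8-dibromo-9-chloro-5,5,9-trimethyl-2-[(triethylsilyl)oxy]-1-[(trimethylsilyl)methyl]spiro[5.5]undec-3-en-1-ol, both C1 epimers | C[Si](C)(C)CC1(O)[C@H](O[Si](CC)(CC)CC)C=C(Br)C(C)(C)[C@]12CC[C@](C)(Cl)[C@@H](Br)C2
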